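**Plan**

- Retrosynthesis: the C2 formyl group is traced back to an ethyl ester, and the pyrrole to an N-tosyl 2,5-dihydropyrrole that aromatises by loss of sulfinate from nitrogen. The ring C3=C4 bond is then cut by ring-closing metathesis, followed by the N–allyl bond, the C2–C3 bond (alkenyl Grignard plus glyoxylate N-tosylimine) and the bond between the first and second chain carbons (icosyl Grignard plus 2,3-dibromopropene).
- Enabling feature: C3 (carrying the henicosyl chain) and C4 (carrying hydrogen) of the pyrrole ring are the two carbons of a trisubstituted ring alkene. That alkene is the union of a 1,1-disubstituted alkene and the terminal alkene of an N-allyl group in a 1,6-diene.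
- Forward: the chain is joined first (C20 + C3), then C2–C3, then the N-allyl group. The single ring closes at C3=C4, base removes the tosyl group as sulfinate to aromatise, and the ester is taken to the aldehyde through the alcohol.
- Stereochemistry: the target has no stereocentre. C2 is racemic in compounds 8–10 and disappears on aromatisation; the ring alkene is cis by necessity.

Key step: step 5

Assumption: ethyl glyoxylate is used as its commercial toluene solution, cracked to the monomer by heating; "tosyl" means (4-methylphenyl)sulfonyl throughout.

**Route**

Step 1
Reactants: 1 1-bromoicosane; 2 2,3-dibromopropene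
Product: 4 2-bromotricos-1-ene, via icosylmagnesium bromide 3 (not isolated)
Conditions: Mg, THF, 50 °C; then 2, CuI (5 mol%), THF, 0 °C to rt
Reagents that add atoms: none
Why: Copper-catalysed allylic substitution by a primary alkyl Grignard reagent displaces the allylic bromide while the vinylic C–Br bond stays inert, and direct and allyl-transposed attack lead to the same 2-bromo-1-alkene, so regiochemistry is not an issue.

Step 2
Reactants: 5 ethyl glyoxylate
Product: 6 ethyl (E)-2-(tosylimino)acetate
Conditions: TsNCO, AlCl3 (cat.), toluene, reflux; concentrated under argon and used at once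
Reagents that add atoms: p-toluenesulfonyl isocyanate, Cc1ccc(cc1)S(=O)(=O)N=C=O
Why: The sulfonyl isocyanate and the aldehyde undergo [2+2] cycloaddition and cycloreversion with loss of CO2 (aza-Wittig-type carbonyl–isocyanate exchange), the standard preparation of N-sulfonyl imines of glyoxylates.

Step 3
Reactants: 4 2-bromotricos-1-ene; 6 ethyl (E)-2-(tosylimino)acetate
Product: 8 ethyl 3-methylidene-2-(tosylamino)tetracosanoate (racemic), via tricos-1-en-2-ylmagnesium bromide 7 (not isolated)
Conditions: Mg, THF, 55 °C; then added slowly to 6 (1.2 equiv), THF, −78 °C; H2O quench, pH 7 buffer work-up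
Reagents that add atoms: none
Why: Magnesium insertion into the vinylic C–Br bond followed by 1,2-addition of the alkenyl Grignard reagent to the C=N bond of an N-sulfonyl alpha-imino ester (an electrophilic glycine equivalent) should be selective because the doubly activated imine carbon reacts far faster than the ester at −78 °C when the Grignard reagent is added to excess imine; the new C2 stereocentre forms as a racemate, which is acceptable because it is destroyed in step 6.

Step 4
Reactants: 8 ethyl 3-methylidene-2-(tosylamino)tetracosanoate
Product: 9 ethyl 2-[allyl(tosyl)amino]-3-methylidenetetracosanoate (racemic)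
Conditions: allyl alcohol, PPh3, DIAD, THF, 0 °C to rt
Reagents that add atoms: allyl alcohol, C=CCO
Why: Mitsunobu N-alkylation of the acidic sulfonamide N–H of an N-tosyl amino ester with a primary alcohol runs under essentially neutral conditions, so the beta,gamma-alkene should not migrate into conjugation with the ester.

Step 5
Reactants: 9 ethyl 2-[allyl(tosyl)amino]-3-methylidenetetracosanoate
Product: 10 ethyl 3-henicosyl-1-tosyl-2,5-dihydro-1H-pyrrole-2-carboxylate (racemic)
Conditions: second-generation Grubbs catalyst RuCl2(=CHPh)(PCy3)(SIMes) (5 mol%), CH2Cl2 (0.01 M), 40 °C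
Reagents that add atoms: none
Why: The ruthenium benzylidene first exchanges with the unhindered N-allyl terminus, the resulting alkylidene adds [2+2] across the tethered 1,1-disubstituted alkene to give a ruthenacyclobutane, and cycloreversion releases the ring alkene and Ru=CH2, which carries the cycle with loss of ethene. This is ring-closing olefin metathesis of an N-sulfonyl diallylamine-type 1,6-diene, the standard route to 3-pyrrolines. The five-membered ring closes by joining C3 to C4 of the future pyrrole, with the henicosyl chain already in place on C3 and hydrogen on C4. No stereocentre is created: C2 is carried through as the racemate and the ring alkene can only be cis. The step needs ring closure to outrun intermolecular metathesis and needs nitrogen kept off ruthenium; the five-membered ring size, the dilution, the reluctance of the 1,1-disubstituted alkene to homodimerise and the non-basic sulfonamide nitrogen should secure both. Escape of ethene from the refluxing solution should drive the closure to completion.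

Step 6
Reactants: 10 ethyl 3-henicosyl-1-tosyl-2,5-dihydro-1H-pyrrole-2-carboxylate
Product: 12 ethyl 3-henicosyl-1H-pyrrole-2-carboxylate, via ethyl 4-henicosyl-2H-pyrrole-5-carboxylate 11 (not isolated)
Conditions: t-BuOK (2.2 equiv), THF, 0 °C to rt; aq NH4Cl
Reagents that add atoms: none
Why: In an E1cB-type elimination, potassium tert-butoxide removes the C2 proton (alpha to the ester and allylic), the enolate expels p-toluenesulfinate from nitrogen to give the 2H-pyrrole, and a base-mediated proton shift from the ring CH2 to nitrogen delivers the aromatic pyrrole, as known for N-sulfonyl 3-pyrrolines.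

Step 7
Reactants: 12 ethyl 3-henicosyl-1H-pyrrole-2-carboxylate
Product: 13 (3-henicosyl-1H-pyrrol-2-yl)methanol
Conditions: LiAlH4, THF, 0 °C, short contact time; H2O/aq NaOH work-up; crude product used at once
Reagents that add atoms: none
Why: LiAlH4 reduction of the ester should stop at the primary alcohol if kept at 0 °C with a basic work-up, conditions chosen to avoid azafulvene-mediated over-reduction to the 2-methylpyrrole and acid-triggered self-condensation of the carbinol.

Step 8
Reactants: 13 (3-henicosyl-1H-pyrrol-2-yl)methanol
Product: 14 3-henicosyl-1H-pyrrole-2-carbaldehyde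
Conditions: activated MnO2 (excess), CH2Cl2, rt
Reagents that add atoms: none
Why: MnO2 oxidises heteroaryl (benzylic-type) carbinols selectively to aldehydes, and the product, a vinylogous formamide, should resist further oxidation.

**Compound list**

1 | 1-bromoicosane | CCCCCCCCCCCCCCCCCCCCBr | starting material
2 | 2,3-dibromopropene | C=C(Br)CBr | starting material
3 | icosylmagnesium bromide (formed in the flask) | CCCCCCCCCCCCCCCCCCCC[Mg]Br | intermediate
4 | 2-bromotricos-1-ene | C=C(Br)CCCCCCCCCCCCCCCCCCCCC | intermediate
5 | ethyl glyoxylate | CCOC(=O)C=O | starting material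
6 | ethyl (E)-2-(tosylimino)acetate | CCOC(=O)/C=N/S(=O)(=O)c1ccc(C)cc1 | intermediate
7 | tricos-1-en-2-ylmagnesium bromide (formed in the flask) | C=C([Mg]Br)CCCCCCCCCCCCCCCCCCCCC | intermediate
8 | ethyl 3-methylidene-2-(tosylamino)tetracosanoate (racemic) | CCCCCCCCCCCCCCCCCCCCCC(=C)C(NS(=O)(=O)c1ccc(C)cc1)C(=O)OCC | intermediate
9 | ethyl 2-[allyl(tosyl)amino]-3-methylidenetetracosanoate (racemic) | CCCCCCCCCCCCCCCCCCCCCC(=C)C(N(CC=C)S(=O)(=O)c1ccc(C)cc1)C(=O)OCC | intermediate
10 | ethyl 3-henicosyl-1-tosyl-2,5-dihydro-1H-pyrrole-2-carboxylate (racemic) | CCCCCCCCCCCCCCCCCCCCCC1=CCN(S(=O)(=O)c2ccc(C)cc2)C1C(=O)OCC | intermediate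
11 | ethyl 4-henicosyl-2H-pyrrole-5-carboxylate (formed in the flask) | CCCCCCCCCCCCCCCCCCCCCC1=CCN=C1C(=O)OCC | intermediate
12 | ethyl 3-henicosyl-1H-pyrrole-2-carboxylate | CCCCCCCCCCCCCCCCCCCCCc1cc[nH]c1C(=O)OCC | intermediate
13 | (3-henicosyl-1H-pyrrol-2-yl)methanol | CCCCCCCCCCCCCCCCCCCCCc1cc[nH]c1CO | intermediate
14 | 3-henicosyl-1H-pyrrole-2-carbaldehyde | CCCCCCCCCCCCCCCCCCCCCc1cc[nH]c1C=O | target

**Step count and risks**

Total steps: 8. Longest linear sequence: 7 steps (steps 1, 3, 4, 5, 6, 7, 8 from 1-bromoicosane); step 2 is a one-step side branch from ethyl glyoxylate.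

Steps most likely to fail:

1. Step 3. The moisture-sensitive N-tosylimine may hydrolyse or oligomerise before the C–C bond forms, and the alkenyl Grignard reagent may attack the ester carbonyl or the imine nitrogen in competition with the imine carbon. The fallback sets out from 5 and from the Grignard reagent 7 (made from 4 as before) and returns to the route at 8. Ethyl glyoxylate 5 is condensed with racemic 2-methylpropane-2-sulfinamide (CuSO4, CH2Cl2, rt) to give the storable ethyl (E)-2-(tert-butylsulfinylimino)acetate F1. Addition of 7 in CH2Cl2 at −78 °C gives ethyl 2-(tert-butylsulfinylamino)-3-methylidenetetracosanoate F2 as a diastereomer mixture, which is of no consequence. HCl in EtOH removes the sulfinyl group to give ethyl 2-amino-3-methylidenetetracosanoate F3, and TsCl with Et3N in CH2Cl2 then gives 8.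

2. Step 7. The N-unprotected pyrrole ester may be over-reduced through an azafulvene to the 2-methylpyrrole, and the electron-rich hydroxymethylpyrrole may self-condense on work-up or during the following oxidation. The fallback sets out from 10 and returns at the target 14, making the redox adjustment before aromatisation so that no free hydroxymethylpyrrole is formed. LiBH4 in THF (0 °C to rt) reduces the ester of 10 to the stable sulfonamide alcohol (3-henicosyl-1-tosyl-2,5-dihydro-1H-pyrrol-2-yl)methanol F4. Dess–Martin periodinane buffered with NaHCO3 in CH2Cl2 gives 3-henicosyl-1-tosyl-2,5-dihydro-1H-pyrrole-2-carbaldehyde F5. DBU in CH2Cl2 at rt then eliminates p-toluenesulfinate from nitrogen and aromatises the ring to 14.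

3. Step 4. Alkylation at the alpha-branched sulfonamide nitrogen may be sluggish, so that the hydrazide by-product is allylated instead, and the 1,1-disubstituted alkene may migrate into conjugation with the ester. The fallback sets out from 8 and returns at 9 by a palladium pi-allyl substitution instead of alcohol activation: allyl methyl carbonate and Pd(PPh3)4 (zerovalent palladium) in THF at rt. The methoxide released on decarboxylation deprotonates the sulfonamide, which captures the pi-allylpalladium cation without any added base. This detour makes no new compound, F0.

**Further compounds**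

F1 | step 3 | ethyl (E)-2-(tert-butylsulfinylimino)acetate (racemic at sulfur) | CCOC(=O)/C=N/S(=O)C(C)(C)C
F2 | step 3 | ethyl 2-(tert-butylsulfinylamino)-3-methylidenetetracosanoate (diastereomer mixture) | CCCCCCCCCCCCCCCCCCCCCC(=C)C(NS(=O)C(C)(C)C)C(=O)OCC
F3 | step 3 | ethyl 2-amino-3-methylidenetetracosanoate (racemic) | CCCCCCCCCCCCCCCCCCCCCC(=C)C(N)C(=O)OCC
F4 | step 7 | (3-henicosyl-1-tosyl-2,5-dihydro-1H-pyrrol-2-yl)methanol (racemic) | CCCCCCCCCCCCCCCCCCCCCC1=CCN(S(=O)(=O)c2ccc(C)cc2)C1CO
F5 | step 7 | 3-henicosyl-1-tosyl-2,5-dihydro-1H-pyrrole-2-carbaldehyde (racemic) | CCCCCCCCCCCCCCCCCCCCCC1=CCN(S(=O)(=O)c2ccc(C)cc2)C1C=O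
F0 | step 4 | none | none
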